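**Remarks on assumptions**
- 4-Bromo-2,5-dimethoxybenzaldehyde (1) is taken to be a catalogue compound; the bromine is then already para to the future C4' oxygen and no separate bromination is needed.
- In steps 7 and 8 the C7 position is assumed to react before C5; the order does not affect the product.
- The aminoenone 13 is hydrolysed with dilute acid, not with carbonate, so that pyrrolidine leaves as its salt before the base-mediated ring closure. The bonds formed and the skeletons of 11 and 15 are unchanged, and both structures match ring B of 19 atom for atom.

## Structural features

Brandisianin A (19) is an isoflavone: benzene ring A is fused to the 4-pyranone ring C (O1, C2, C3, C4, C4a, C8a), and aryl ring B is attached to C3 through a single C3–C1' bond. Ring A carries free hydroxyls at C5 (hydrogen-bonded to the C4 carbonyl) and C7. Ring B carries methoxy groups at C2' and C5' and a 3-methylbut-2-enyl (prenyl) ether at C4'. There is no stereocentre and no configurational double bond, so the problem is one of connectivity and chemoselectivity only. The fragile elements are the prenyl aryl ether and C2 of the pyranone. The ether is cleaved or cyclised by protic and Lewis acids, reduced by hydrogenation, ionised by zerovalent palladium and rearranged on strong heating. C2 can be attacked by hard nucleophiles with opening of ring C. The real difficulty is the end game: two phenols on ring A must be freed while two methyl ethers and the prenyl ether on ring B stay, which excludes benzyl, methyl and acetal protection of the ring A oxygens. The key step uses the phloroglucinol pattern of ring A: O1 (on C8a), the C5 oxygen and the C7 oxygen are mutually meta and each is ortho or para to the C4 carbonyl. All three C–O bonds can therefore be made by nucleophilic aromatic substitution on one symmetrical 2,4,6-trifluorobenzoyl unit, the O1–C8a bond intramolecularly with closure of ring C.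

## Logic of the disconnections

**19 to 17.** The two phenolic O–H bonds at C5 and C7 are traced back to O–CH2CH2SiMe3 bonds. Fluoride is the one deprotecting agent to which the methyl ethers, the prenyl ether and the pyranone are all indifferent. No skeletal simplification results, but the end game becomes orthogonal to ring B. The forward step must cleave both groups by attack at silicon and β-elimination without base damage at C2.

**17 to 15.** The C5–O and C7–O bonds are cut, leaving C–F at both carbons. Both positions are activated by the C4 carbonyl, and fluorine is an inert placeholder for oxygen in all earlier steps. The gain is that ring A needs no protecting group while the ring system is built. The forward step is a twofold substitution by an alkoxide that must prefer the C–F carbons to C2, under strictly dry conditions.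

**15 to 11 and 12.** Two bonds of ring C are cut, C3–C4 and O1–C8a. This gives a ring B enamine carrying C2 and C3 and a ring A acid chloride carrying C4; O1 comes from water. This is the largest simplification of the route: the bicyclic core falls into two pieces of similar size, one of them bought. The forward step demands C-acylation at the enamine β-carbon, hydrolysis without loss of the formyl carbon, and closure on one of two equivalent ortho fluorines with the liberated amine kept away from the fluoroarene.

**11 to 9 and 10.** The enamine C–N bond is cut. The enamine is the simplest nucleophilic form of the two-carbon side chain, and 10 is bought. The forward step needs removal of water and of excess amine, and 9 must be used fresh.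

**9 to 8.** Only the oxidation level changes; the alcohol is the stable form of the side chain. The oxidant must be mild, close to neutral and stop at the aldehyde.

**8 to 5 and 6.** The C1'–CH2 bond is cut into an aryl anion (7, from 5 by halogen–metal exchange) and a two-carbon electrophile. Both side-chain carbons arrive in one step under basic conditions that are harmless to the prenyl ether. The exchange must outrun deprotonation next to the allylic ether oxygen, and the anion must be captured efficiently.

**5 to 3 and 4.** The O–CH2 bond of the prenyl ether is cut. The prenyl group can go on early because every later step is basic, neutral, fluoride-mediated or only briefly and mildly acidic. The forward step must give O- rather than C-alkylation without rearrangement.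

**3 to 1.** The C4'–O bond is traced to the C–CHO bond of 1 by oxidative aryl migration. 1 already holds both methoxy groups and the bromine in the right places, so no regiochemical question remains. The forward step needs aryl rather than hydride migration.

## Other disconnections considered

**Alternative 1:** The cut removes C4 altogether: C3–C4 and C4–C4a are disconnected and the carbonyl carbon comes from carbon monoxide A3. The precursor is the (Z)-enol triflate A2, in which ring A is already joined to C2 through O1.
- Forward key step: Pd(OAc)2 and tricyclohexylphosphine would give zerovalent palladium, which inserts into the C3–OTf bond. Insertion of A3 gives an acylpalladium species that metalates the ring A C–H bond ortho to O1, and reductive elimination closes ring C to give A1.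
- In favour: ring A enters with both oxygens in place, so no C–F to C–O exchange is needed. C4 comes from a one-carbon feedstock and ring A needs no halogen, which is better atom economy than a unit that sheds three fluorides.
- Against: A1 carries a benzyl ether at C4' and methoxymethyl groups at C5 and C7, presumably because a prenyl ether offers zerovalent palladium an allylic C–O bond and an alkene. The end game then needs debenzylation (hydrogenolysis endangers the C2=C3 bond), prenylation, and acid cleavage of two acetals beside the new prenyl ether. That is the protecting-group clash the chosen plan avoids.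
- Further points against: A2 must be made as one regio- and stereoisomer, the C–H bond to be acylated lies between two oxygen substituents, and the acylpalladium species has other outlets such as decarbonylation.
- Comparison: both plans close ring C in one operation with two new bonds, and both remove regiochemical doubt by the symmetry of the ring A partner; on these points they are equal. The alternative is better in atom economy. Mechanistically the chosen plan rests on two long-established polar steps, whereas a carbonylative C–H acylation starting from an enol triflate of this kind would have to be established. The alternative is expected to be at least two end-game steps longer. Both plans handle a toxic gas (A3 there, 6 here), so that point is a draw.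

**Alternative 2:** Rings C and B are assembled first and ring A is built last. C4a–C5, C5–C6 and C7–C8 are cut (C8–C8a arises in the Wolff shift), leading to the pyranonyl diazomethyl ketone A5 and the silyloxyalkyne A6. A5 would come from kojic acid A7 by cross-coupling at C5 with a boron derivative of 5 and conversion of the hydroxymethyl group into the diazoketone.
- Forward key step: irradiation of A5 gives, by Wolff rearrangement, a vinylketene whose vinyl part is a pyranone C=C bond. (2+2) cycloaddition with A6, four-electron ring opening, six-electron electrocyclisation and tautomerisation would give A4, with C5–OH free and C7–O silylated.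
- In favour: the oxygen pattern follows from the polarity of A6, the prenyl ether is already present, and one fluoride desilylation finishes the synthesis. That is one end-game step against two, and no alkoxide ever meets the pyranone; on both points the alternative is better than the chosen plan.
- Against: the C=C bond of a vinylogous ester must serve as the vinyl group of the ketene, which is an extrapolation. 4-Pyranones are photoactive themselves, and the prenyl alkene is a possible ketene trap. A5 needs a hazardous diazoalkane or a diazo-transfer sequence, and A6 is a moisture-sensitive reagent that must be prepared.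
- Comparison: structurally both plans are convergent and free of regiochemical ambiguity (equal). Mechanistically four pericyclic events in series leave more room for diversion than an acylation followed by an intramolecular substitution. In step count roughly five or six steps to A5, plus the preparation of A6 and of the boron reagent, make the total higher.

**Alternative 3:** Ring C is cut at O1–C8a and C4–C4a, so that ring A arrives as an aryne and C2, C3 and C4 arrive as the formylarylacetate enol A10.
- Forward key step: CsF would release aryne A11 from silylaryl triflate A9. The enolate oxygen of A10 adds to the aryne carbon remote from the neighbouring alkoxy group (O1–C8a). The aryl anion formed next to that alkoxy group attacks the ester (C4–C4a) and closes ring C to A8.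
- In favour: mild conditions (fluoride at ambient temperature), a convergent union, ring A oxygens present from the start, and an inductive bias of the 3-alkoxy aryne that points to the 5,7-pattern. In forming two ring C bonds in one flask it equals the chosen plan. It is better in that its key step needs neither an acid chloride nor a hydrolysis stage, and it has one end-game step against two.
- Against: the enolate is ambident, and attack through carbon followed by acyl transfer, the usual course of arynes with β-dicarbonyl compounds, would compete. Regiocontrol rests on a bias, whereas the chosen plan has true equivalence of the two ortho positions. A9 needs several steps from a 3,5-dioxygenated phenol. The final step is acid cleavage of two acetals beside the prenyl ether, with the C7 acetal the slow one.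
- Comparison: structurally both plans bring in the complete ring B unit with the prenyl ether in place (equal). Mechanistically the outcome depends on O- versus C-selectivity towards a very reactive intermediate, which is harder to argue than a stepwise acylation and substitution. About four extra steps on the ring A side make the total higher.

Key step: step 6

## Route

Step 1
Reactants: 1 4-bromo-2,5-dimethoxybenzaldehyde
Product: 3 4-bromo-2,5-dimethoxyphenol, via aryl formate 2 (not isolated)
Conditions: mCPBA, CH2Cl2, 0 °C to rt; then K2CO3 (cat.), MeOH, rt
Reagents that add atoms: mCPBA (3-chloroperoxybenzoic acid), OOC(=O)c1cccc(Cl)c1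
Why: Baeyer–Villiger oxidation of an electron-rich benzaldehyde (Dakin-type): the ortho-methoxyaryl group migrates in preference to hydride in the Criegee adduct, and methanol transesterifies formate 2; the aryl bromide is inert to the peracid.

Step 2
Reactants: 3 4-bromo-2,5-dimethoxyphenol; 4 prenyl bromide
Product: 5 1-bromo-2,5-dimethoxy-4-(3-methylbut-2-enyloxy)benzene
Conditions: K2CO3, DMF, rt
Reagents that add atoms: none
Why: Williamson ether synthesis: the phenoxide displaces bromide from the primary allylic halide at oxygen in a polar aprotic solvent, and room temperature excludes Claisen rearrangement.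

Step 3
Reactants: 5 1-bromo-2,5-dimethoxy-4-(3-methylbut-2-enyloxy)benzene; 6 ethylene oxide
Product: 8 2-[2,5-dimethoxy-4-(3-methylbut-2-enyloxy)phenyl]ethanol, via aryllithium 7 (not isolated)
Conditions: n-BuLi, THF, −78 °C; then 6 (THF solution), −78 °C to rt; H2O
Reagents that add atoms: none
Why: Bromine–lithium exchange is faster at −78 °C than deprotonation next to the allylic ether oxygen, and the ortho-methoxy group stabilises 7; ring opening of the epoxide by the aryl anion adds both side-chain carbons under basic conditions.

Step 4
Reactants: 8 2-[2,5-dimethoxy-4-(3-methylbut-2-enyloxy)phenyl]ethanol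
Product: 9 2-[2,5-dimethoxy-4-(3-methylbut-2-enyloxy)phenyl]acetaldehyde
Conditions: Dess–Martin periodinane, CH2Cl2, 0 °C to rt
Reagents that add atoms: none
Why: Dess–Martin oxidation stops at the aldehyde under anhydrous, nearly neutral conditions and leaves the trisubstituted alkene and the aryl ethers alone; 9 is carried on crude at once because arylacetaldehydes enolise and self-condense.

Step 5
Reactants: 9 2-[2,5-dimethoxy-4-(3-methylbut-2-enyloxy)phenyl]acetaldehyde; 10 pyrrolidine
Product: 11 (E)-1-{2-[2,5-dimethoxy-4-(3-methylbut-2-enyloxy)phenyl]ethenyl}pyrrolidine
Conditions: 4 Å molecular sieves, toluene, 0 °C to rt; filter, evaporate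
Reagents that add atoms: none
Why: Enamine condensation of an enolisable aldehyde with a secondary amine; dehydration over sieves should give the conjugated (E)-β-aminostyrene as the thermodynamic isomer, and the excess volatile amine is stripped off so that it cannot consume the acid chloride.

Step 6
Reactants: 11 (E)-1-{2-[2,5-dimethoxy-4-(3-methylbut-2-enyloxy)phenyl]ethenyl}pyrrolidine; 12 2,4,6-trifluorobenzoyl chloride
Product: 15 5,7-difluoro-3-[2,5-dimethoxy-4-(3-methylbut-2-enyloxy)phenyl]-4H-chromen-4-one, via aminoenone 13 (not isolated), via hydroxyenone 14 (not isolated)
Conditions: Et3N, THF, 0 °C to rt; then 1 M aq HCl, 0 °C to rt, extractive removal of the amine salts; then K2CO3, MeCN, 50 °C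
Reagents that add atoms: water, O
Why: This is a Stork enamine acylation followed by intramolecular nucleophilic aromatic substitution, the oxygen counterpart of the enamine and 2-halobenzoyl chloride route to 4-quinolones and a known entry to chromones. The β-carbon of 11, which bears ring B, attacks the acid chloride; N-acylation is reversible, so the C-acyl iminium ion accumulates and Et3N removes HCl to give the vinylogous amide 13 (bond C3–C4). Cold dilute acid hydrolyses 13 by C-protonation and addition of water to the iminium carbon, giving the hydrogen-bonded 3-hydroxyenone 14, whose enol oxygen is the future O1; pyrrolidine leaves in the aqueous phase as its salt and so cannot attack the fluoroarene or C2 of the product. K2CO3 then deprotonates 14, and the enolate oxygen adds to an ortho C–F carbon in a 6-exo-trig sense; the Meisenheimer intermediate is stabilised by the ketone and the two other fluorines and loses fluoride, closing ring C (bond O1–C8a). No stereocentre is formed. The step needs C- over N-acylation, which the reversibility of N-acylation provides, and monoacylation, which follows because 13 is a deactivated vinylogous amide. It also needs a single cyclisation product, which the equivalence of the two ortho fluorines guarantees; the para fluorine is out of reach of the enolate oxygen. The contact with dilute acid is short and cold, which a prenyl aryl ether should tolerate.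

Step 7
Reactants: 15 5,7-difluoro-3-[2,5-dimethoxy-4-(3-methylbut-2-enyloxy)phenyl]-4H-chromen-4-one
Product: 17 5,7-bis[2-(trimethylsilyl)ethoxy]-3-[2,5-dimethoxy-4-(3-methylbut-2-enyloxy)phenyl]-4H-chromen-4-one, via monoether 16 (not isolated)
Conditions: Me3SiCH2CH2OH, NaH, THF, 0 °C; then 15, 0 to 40 °C
Reagents that add atoms: 2-(trimethylsilyl)ethanol, C[Si](C)(C)CCO
Why: Twofold nucleophilic aromatic substitution: each C–F carbon is ortho or para to the C4 carbonyl, which takes up the Meisenheimer charge, and the first alkoxy group is meta to the second site and so does not deactivate it; dry conditions keep any alkoxide adduct at C2 reversible.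

Step 8
Reactants: 17 5,7-bis[2-(trimethylsilyl)ethoxy]-3-[2,5-dimethoxy-4-(3-methylbut-2-enyloxy)phenyl]-4H-chromen-4-one
Product: 19 brandisianin A, via monophenol 18 (not isolated)
Conditions: TBAF, THF, rt to 50 °C; then dilute aq HCl to pH 5
Reagents that add atoms: none
Why: Fluoride-induced β-elimination of 2-(trimethylsilyl)ethyl aryl ethers: fluoride attacks silicon and ethene and the phenoxide are expelled, the phenoxides being good leaving groups because they are conjugated with or chelated to the C4 carbonyl; methyl and prenyl aryl ethers are inert to fluoride.

## Compound list

1 | 4-bromo-2,5-dimethoxybenzaldehyde | O=Cc1cc(OC)c(Br)cc1OC | starting material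
2 | 4-bromo-2,5-dimethoxyphenyl formate | O=COc1cc(OC)c(Br)cc1OC | intermediate
3 | 4-bromo-2,5-dimethoxyphenol | Oc1cc(OC)c(Br)cc1OC | intermediate
4 | prenyl bromide (1-bromo-3-methylbut-2-ene) | CC(C)=CCBr | starting material
5 | 1-bromo-2,5-dimethoxy-4-(3-methylbut-2-enyloxy)benzene | COc1cc(OCC=C(C)C)c(OC)cc1Br | intermediate
6 | ethylene oxide (oxirane) | C1CO1 | starting material
7 | [2,5-dimethoxy-4-(3-methylbut-2-enyloxy)phenyl]lithium | [Li]c1cc(OC)c(OCC=C(C)C)cc1OC | intermediate
8 | 2-[2,5-dimethoxy-4-(3-methylbut-2-enyloxy)phenyl]ethanol | OCCc1cc(OC)c(OCC=C(C)C)cc1OC | intermediate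
9 | 2-[2,5-dimethoxy-4-(3-methylbut-2-enyloxy)phenyl]acetaldehyde | O=CCc1cc(OC)c(OCC=C(C)C)cc1OC | intermediate
10 | pyrrolidine | C1CCNC1 | starting material
11 | (E)-1-{2-[2,5-dimethoxy-4-(3-methylbut-2-enyloxy)phenyl]ethenyl}pyrrolidine | C1CCN(C1)/C=C/c1cc(OC)c(OCC=C(C)C)cc1OC | intermediate
12 | 2,4,6-trifluorobenzoyl chloride | O=C(Cl)c1c(F)cc(F)cc1F | starting material
13 | (E)-2-[2,5-dimethoxy-4-(3-methylbut-2-enyloxy)phenyl]-3-(pyrrolidin-1-yl)-1-(2,4,6-trifluorophenyl)prop-2-en-1-one | O=C(c1c(F)cc(F)cc1F)/C(=C/N1CCCC1)c1cc(OC)c(OCC=C(C)C)cc1OC | intermediate
14 | (Z)-3-hydroxy-2-[2,5-dimethoxy-4-(3-methylbut-2-enyloxy)phenyl]-1-(2,4,6-trifluorophenyl)prop-2-en-1-one | O=C(c1c(F)cc(F)cc1F)/C(=C\O)c1cc(OC)c(OCC=C(C)C)cc1OC | intermediate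
15 | 5,7-difluoro-3-[2,5-dimethoxy-4-(3-methylbut-2-enyloxy)phenyl]-4H-chromen-4-one | COc1cc(-c2coc3cc(F)cc(F)c3c2=O)c(OC)cc1OCC=C(C)C | intermediate
16 | 5-fluoro-7-[2-(trimethylsilyl)ethoxy]-3-[2,5-dimethoxy-4-(3-methylbut-2-enyloxy)phenyl]-4H-chromen-4-one | COc1cc(-c2coc3cc(OCC[Si](C)(C)C)cc(F)c3c2=O)c(OC)cc1OCC=C(C)C | intermediate
17 | 5,7-bis[2-(trimethylsilyl)ethoxy]-3-[2,5-dimethoxy-4-(3-methylbut-2-enyloxy)phenyl]-4H-chromen-4-one | COc1cc(-c2coc3cc(OCC[Si](C)(C)C)cc(OCC[Si](C)(C)C)c3c2=O)c(OC)cc1OCC=C(C)C | intermediate
18 | 7-hydroxy-5-[2-(trimethylsilyl)ethoxy]-3-[2,5-dimethoxy-4-(3-methylbut-2-enyloxy)phenyl]-4H-chromen-4-one | COc1cc(-c2coc3cc(O)cc(OCC[Si](C)(C)C)c3c2=O)c(OC)cc1OCC=C(C)C | intermediate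
19 | brandisianin A, 5,7-dihydroxy-3-[2,5-dimethoxy-4-(3-methylbut-2-enyloxy)phenyl]-4H-chromen-4-one | COc1cc(-c2coc3cc(O)cc(O)c3c2=O)c(OC)cc1OCC=C(C)C | target

## Step count and least certain steps

Total: 8 steps. Longest linear sequence: 8 steps, from 1 to 19; compounds 4, 6, 10 and 12 are bought.

**Step 6 (key step).** The likely failure is slow C–C bond formation between a hindered enamine β-carbon, which bears an ortho-methoxyaryl group, and a 2,6-disubstituted acid chloride. That would leave time for hydrolysis of the moisture-sensitive enamine and for N-acylation that does not revert. A second risk is retro-Claisen loss of the formyl carbon from 14 during the basic ring closure.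
Fallback, from 9 back to 14 and then 15: the C3–C4 bond is made by carbonyl addition instead. 1,3,5-Trifluorobenzene is lithiated with n-BuLi in THF at −78 °C to 2,4,6-trifluorophenyllithium F1. This adds to the aldehyde of 9 to give (±)-2-[2,5-dimethoxy-4-(3-methylbut-2-enyloxy)phenyl]-1-(2,4,6-trifluorophenyl)ethanol F2. Dess–Martin oxidation gives the deoxybenzoin 2-[2,5-dimethoxy-4-(3-methylbut-2-enyloxy)phenyl]-1-(2,4,6-trifluorophenyl)ethanone F3. Heating with N,N-dimethylformamide dimethyl acetal introduces C2 as (E)-3-(dimethylamino)-2-[2,5-dimethoxy-4-(3-methylbut-2-enyloxy)phenyl]-1-(2,4,6-trifluorophenyl)prop-2-en-1-one F4. Dilute aqueous HCl converts F4 into 14, and K2CO3 closes ring C to 15 as in the main route.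

**Step 7.** The likely failure is conjugate addition of the alkoxide at C2 with opening of ring C and, if water is present, irreversible loss of C2 as formate. The second displacement at the chelated C5 position may also stall, and the β-silyl alkoxide may fragment in a Peterson-type elimination on warming.
Fallback, from 15 directly to 19: a weakly basic hydroxide surrogate replaces the alkoxide. (E)-Benzaldoxime and Cs2CO3 in DMSO at 60–80 °C would displace fluoride through the oximate oxygen. The O-aryl oxime collapses in the flask to the phenoxide and benzonitrile, first giving 5-fluoro-7-hydroxy-3-[2,5-dimethoxy-4-(3-methylbut-2-enyloxy)phenyl]-4H-chromen-4-one F5 and, after the second displacement, 19. Compound 17 and step 8 are bypassed.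

**Step 3.** The likely failure is loss of the aryllithium by protonation, butylation by the 1-bromobutane formed in the exchange, or deprotonation next to the allylic ether oxygen, because aryllithiums open ethylene oxide only slowly at low temperature.
Fallback, from 5 back to 9: Suzuki–Miyaura coupling of 5 with (E)-2-(2-ethoxyethenyl)-4,4,5,5-tetramethyl-1,3,2-dioxaborolane (Pd(dppf)Cl2, K2CO3, dioxane/water, 80 °C) should give (E)-1-(2-ethoxyethenyl)-2,5-dimethoxy-4-(3-methylbut-2-enyloxy)benzene F6. Oxidative addition of zerovalent palladium to the aryl bromide should outrun ionisation of the trisubstituted allylic ether. Brief hydrolysis of the enol ether with dilute aqueous HCl in THF gives 9, without the organolithium, compound 6 or the oxidation.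

**Step 4.** The likely failure is enolisation-driven self-condensation and autoxidation of the electron-rich arylacetaldehyde during work-up and concentration.
Fallback, from 5 (through 7) back to 11, so that the free aldehyde 9 is never formed: aryllithium 7 is quenched with DMF to give 2,5-dimethoxy-4-(3-methylbut-2-enyloxy)benzaldehyde F7. Diethyl (pyrrolidin-1-ylmethyl)phosphonate is deprotonated with n-BuLi in THF at −78 °C to diethyl [lithio(pyrrolidin-1-yl)methyl]phosphonate F8. F8 adds to F7, and on warming the adduct loses lithium diethyl phosphate in a Horner–Wadsworth–Emmons-type enamine synthesis, giving 11 directly.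

## Further compounds

F1 | step 6 | 2,4,6-trifluorophenyllithium | [Li]c1c(F)cc(F)cc1F
F2 | step 6 | (±)-2-[2,5-dimethoxy-4-(3-methylbut-2-enyloxy)phenyl]-1-(2,4,6-trifluorophenyl)ethanol | OC(Cc1cc(OC)c(OCC=C(C)C)cc1OC)c1c(F)cc(F)cc1F
F3 | step 6 | 2-[2,5-dimethoxy-4-(3-methylbut-2-enyloxy)phenyl]-1-(2,4,6-trifluorophenyl)ethanone | O=C(Cc1cc(OC)c(OCC=C(C)C)cc1OC)c1c(F)cc(F)cc1F
F4 | step 6 | (E)-3-(dimethylamino)-2-[2,5-dimethoxy-4-(3-methylbut-2-enyloxy)phenyl]-1-(2,4,6-trifluorophenyl)prop-2-en-1-one | CN(C)/C=C(/C(=O)c1c(F)cc(F)cc1F)c1cc(OC)c(OCC=C(C)C)cc1OC
F5 | step 7 | 5-fluoro-7-hydroxy-3-[2,5-dimethoxy-4-(3-methylbut-2-enyloxy)phenyl]-4H-chromen-4-one | COc1cc(-c2coc3cc(O)cc(F)c3c2=O)c(OC)cc1OCC=C(C)C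
F6 | step 3 | (E)-1-(2-ethoxyethenyl)-2,5-dimethoxy-4-(3-methylbut-2-enyloxy)benzene | CCO/C=C/c1cc(OC)c(OCC=C(C)C)cc1OC
F7 | step 4 | 2,5-dimethoxy-4-(3-methylbut-2-enyloxy)benzaldehyde | O=Cc1cc(OC)c(OCC=C(C)C)cc1OC
F8 | step 4 | diethyl [lithio(pyrrolidin-1-yl)methyl]phosphonate | [Li+].CCOP(=O)(OCC)[CH-]N1CCCC1
A1 | alternative 1 | 3-[4-(benzyloxy)-2,5-dimethoxyphenyl]-5,7-bis(methoxymethoxy)-4H-chromen-4-one | COCOc1cc(OCOC)c2c(c1)occ(-c1cc(OC)c(OCc3ccccc3)cc1OC)c2=O
A2 | alternative 1 | (Z)-1-[4-(benzyloxy)-2,5-dimethoxyphenyl]-2-[3,5-bis(methoxymethoxy)phenoxy]ethenyl trifluoromethanesulfonate | COCOc1cc(OCOC)cc(O/C=C(\OS(=O)(=O)C(F)(F)F)c2cc(OC)c(OCc3ccccc3)cc2OC)c1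
A3 | alternative 1 | carbon monoxide | [C-]#[O+]
A4 | alternative 2 | 5-hydroxy-7-(triisopropylsilyloxy)-3-[2,5-dimethoxy-4-(3-methylbut-2-enyloxy)phenyl]-4H-chromen-4-one | COc1cc(-c2coc3cc(O[Si](C(C)C)(C(C)C)C(C)C)cc(O)c3c2=O)c(OC)cc1OCC=C(C)C
A5 | alternative 2 | 2-(2-diazoacetyl)-5-[2,5-dimethoxy-4-(3-methylbut-2-enyloxy)phenyl]-4H-pyran-4-one | COc1cc(-c2coc(C(=O)C=[N+]=[N-])cc2=O)c(OC)cc1OCC=C(C)C
A6 | alternative 2 | (ethynyloxy)triisopropylsilane | C#CO[Si](C(C)C)(C(C)C)C(C)C
A7 | alternative 2 | kojic acid, 5-hydroxy-2-(hydroxymethyl)-4H-pyran-4-one | OCc1cc(=O)c(O)co1
A8 | alternative 3 | 5,7-bis(methoxymethoxy)-3-[2,5-dimethoxy-4-(3-methylbut-2-enyloxy)phenyl]-4H-chromen-4-one | COCOc1cc(OCOC)c2c(c1)occ(-c1cc(OC)c(OCC=C(C)C)cc1OC)c2=O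
A9 | alternative 3 | 3,5-bis(methoxymethoxy)-2-(trimethylsilyl)phenyl trifluoromethanesulfonate | COCOc1cc(OCOC)c([Si](C)(C)C)c(OS(=O)(=O)C(F)(F)F)c1
A10 | alternative 3 | methyl (Z)-3-hydroxy-2-[2,5-dimethoxy-4-(3-methylbut-2-enyloxy)phenyl]prop-2-enoate | COC(=O)/C(=C\O)c1cc(OC)c(OCC=C(C)C)cc1OC
A11 | alternative 3 | 3,5-bis(methoxymethoxy)benzyne (1,2-didehydro-3,5-bis(methoxymethoxy)benzene) | COCOC1=CC(OCOC)=CC#C1
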